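Last operation: fluoride removes four silyl ethers from a tetrasilyl flavanone, so no C–C bond is made once the stereocentre exists.
Key disconnection C2–C1': taking ring B off C2 and restoring C2=C3 leads back to an achiral 8-substituted 7-silyloxy-4H-chromen-4-one and a 3,4-bis(silyloxy)phenylboronic acid. In the forward direction, one rhodium/chiral-diene 1,4-addition joins the two halves, makes the last C–C bond and sets the only stereocentre (2S).
Enabling feature: in ring C, C2 is both the β-carbon of the C4 ketone (C2–C3–C4=O) and the carbon bonded to O1, and it carries only H besides the aryl group. Its dehydro form is therefore the flat, s-trans-locked enone of a 4-pyranone ring, with two enantiotopic faces and an unhindered electrophilic C2.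
C8 side chain: Claisen transfer of an allyl group from O7 to C8, cross-metathesis with methacrolein for the (E)-trisubstituted alkene, then 1,2-reduction of the enal.
Ring order: no ring is built. Rings A and C are bought fused in 7-hydroxychromone and ring B in 4-bromocatechol; ring C only passes from pyranone to dihydropyranone in the key step.

Key step: step 9

Assumption: the facial sense of the (S,S)-diene–rhodium catalyst is taken from its behaviour toward six-membered cyclic enones; if the chromone binds the other way round, the (R,R)-ligand is used instead and nothing else changes.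

Step 1
Reactants: 1 7-hydroxy-4H-chromen-4-one; 2 allyl bromide
Product: 3 7-(prop-2-en-1-yloxy)-4H-chromen-4-one
Conditions: K2CO3, acetone, reflux
Reagents that add atoms: none
Why: Williamson ether synthesis: the acidic 7-OH is the only nucleophilic site of 1, and potassium carbonate is too weak a base to open the pyranone ring.

Step 2
Reactants: 3 7-(prop-2-en-1-yloxy)-4H-chromen-4-one
Product: 5 7-hydroxy-8-(prop-2-en-1-yl)-4H-chromen-4-one, via ortho-dienone 4 (not isolated)
Conditions: N,N-diethylaniline, 200 °C, sealed vessel, argon
Reagents that add atoms: none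
Why: Aromatic Claisen rearrangement, a suprafacial [3,3]-shift to ortho-dienone 4 followed by tautomerisation, in which the higher double-bond character of C7–C8 compared with C6–C7 in the benzopyranone should send the allyl group to C8, as is usual for 7-allyloxy chromones and coumarins.

Step 3
Reactants: 5 7-hydroxy-8-(prop-2-en-1-yl)-4H-chromen-4-one
Product: 6 7-[(tert-butyldimethylsilyl)oxy]-8-(prop-2-en-1-yl)-4H-chromen-4-one
Conditions: TBSCl, imidazole, DMF, rt
Reagents that add atoms: tert-butyldimethylsilyl chloride (TBSCl), CC(C)(C)[Si](C)(C)Cl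
Why: Silyl ether formation with imidazole as base and nucleophilic catalyst, which removes the acidic phenol so that it can neither add to the enal of step 4 in an oxa-Michael sense nor deactivate the chromone as a phenoxide in step 9.

Step 4
Reactants: 6 7-[(tert-butyldimethylsilyl)oxy]-8-(prop-2-en-1-yl)-4H-chromen-4-one; 7 methacrolein
Product: 8 (2E)-4-{7-[(tert-butyldimethylsilyl)oxy]-4-oxo-4H-chromen-8-yl}-2-methylbut-2-enal
Conditions: second-generation Hoveyda–Grubbs catalyst (5 mol %), excess 7, CH2Cl2, 40 °C
Reagents that add atoms: none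
Why: Olefin cross-metathesis between a terminal alkene and an electron-poor 1,1-disubstituted alkene that does not homodimerise, a pairing known to favour the cross product and, under thermodynamic control, the (E)-enal with the formyl group trans to the CH2–aryl group.

Step 5
Reactants: 8 (2E)-4-{7-[(tert-butyldimethylsilyl)oxy]-4-oxo-4H-chromen-8-yl}-2-methylbut-2-enal
Product: 9 7-[(tert-butyldimethylsilyl)oxy]-8-[(2E)-4-hydroxy-3-methylbut-2-en-1-yl]-4H-chromen-4-one
Conditions: NaBH4, CeCl3·7H2O, MeOH/THF, −78 to −40 °C; aq NH4Cl
Reagents that add atoms: none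
Why: Luche reduction: the cerium-modified borohydride adds 1,2 to the aldehyde much faster than to the vinylogous-ester carbonyl C4 of the chromone, and the alkene geometry is not touched.

Step 6
Reactants: 9 7-[(tert-butyldimethylsilyl)oxy]-8-[(2E)-4-hydroxy-3-methylbut-2-en-1-yl]-4H-chromen-4-one
Product: 10 7-[(tert-butyldimethylsilyl)oxy]-8-{(2E)-4-[(tert-butyldimethylsilyl)oxy]-3-methylbut-2-en-1-yl}-4H-chromen-4-one
Conditions: TBSCl, imidazole, DMF, rt
Reagents that add atoms: tert-butyldimethylsilyl chloride (TBSCl), CC(C)(C)[Si](C)(C)Cl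
Why: Silyl ether formation at the primary allylic alcohol, which keeps the hydroxyl group away from rhodium in step 9 and would also re-silylate any O7 that had been bared in step 5.

Step 7
Reactants: 11 4-bromobenzene-1,2-diol (4-bromocatechol)
Product: 12 4-bromo-1,2-bis[(tert-butyldimethylsilyl)oxy]benzene
Conditions: TBSCl (2.4 equiv), imidazole, DMF, rt
Reagents that add atoms: tert-butyldimethylsilyl chloride (TBSCl), CC(C)(C)[Si](C)(C)Cl
Why: Double silyl ether formation, which masks the oxidation-prone and metal-binding catechol with groups that survive organolithium chemistry and leave with fluoride.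

Step 8
Reactants: 12 4-bromo-1,2-bis[(tert-butyldimethylsilyl)oxy]benzene
Product: 15 {3,4-bis[(tert-butyldimethylsilyl)oxy]phenyl}boronic acid, via aryllithium 13 (not isolated), via lithium triisopropoxyborate 14 (not isolated)
Conditions: n-BuLi, THF, −78 °C; B(OiPr)3, −78 °C to rt; dilute aq HCl, 0 °C
Reagents that add atoms: n-butyllithium, [Li]CCCC (lithium of 13 and 14); triisopropyl borate, CC(C)OB(OC(C)C)OC(C)C; water, O
Why: Bromine–lithium exchange followed by electrophilic borylation and hydrolysis of the borate, which is safe here because lithium sits meta and para to the silyloxy groups, so that no silyl migration from oxygen to carbon can occur.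

Step 9
Reactants: 10 7-[(tert-butyldimethylsilyl)oxy]-8-{(2E)-4-[(tert-butyldimethylsilyl)oxy]-3-methylbut-2-en-1-yl}-4H-chromen-4-one; 15 {3,4-bis[(tert-butyldimethylsilyl)oxy]phenyl}boronic acid
Product: 16 (2S)-2-{3,4-bis[(tert-butyldimethylsilyl)oxy]phenyl}-7-[(tert-butyldimethylsilyl)oxy]-8-{(2E)-4-[(tert-butyldimethylsilyl)oxy]-3-methylbut-2-en-1-yl}-2,3-dihydro-4H-chromen-4-one
Conditions: [RhCl(C2H4)2]2 (2.5 mol %), (1S,4S)-2,5-diphenylbicyclo[2.2.2]octa-2,5-diene ((S,S)-Ph-bod*, 5.5 mol %), aq KOH (10 mol %), 15 (2.5 equiv, in portions), toluene/H2O 10:1, 40 °C, argon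
Reagents that add atoms: none
Why: Hayashi–Miyaura reaction: the hydroxorhodium–diene complex formed from [RhCl(C2H4)2]2, the ligand and KOH takes the aryl group from 15 by transmetalation, C2=C3 of 10 binds to rhodium and inserts into the Rh–aryl bond so that the aryl group ends on C2, and water protonates the oxa-π-allyl rhodium enolate at C3, which returns the hydroxo complex and leaves boric acid. The closest known reaction type is this very one, the rhodium-catalysed asymmetric 1,4-addition of arylboronic acids to 4H-chromen-4-ones with chiral diene or electron-poor biaryl bisphosphine ligands, which gives flavanones. No ring is closed; ring C is only taken from the pyranone to the dihydropyranone level. The new stereocentre C2 is controlled by the ligand alone, because 10 is flat and achiral: in the C2-symmetric (S,S)-diene complex the phenyl group next to the free site forces the chromone to bind with C4=O turned away from it, which exposes the Re face of C2 to the migrating aryl group and should give 2S. The step needs 1,4- over 1,2-addition, attack on C2=C3 and not on the side-chain alkene, and survival of the O1–C2 bond; these are secured by the unsubstituted, carbonyl-polarised C2, by the unactivated trisubstituted side-chain alkene with its poor silyloxy leaving group, by the silyl cap on O7 that prevents a deactivating phenoxide, and by the nearly neutral two-phase medium in which protonation of the enolate outruns E1cB ring opening to the chalcone. In this one operation two achiral fragments of similar size are joined, the carbon skeleton is completed and the base-labile stereocentre is created so late that it meets only one further, weakly acidic step.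

Step 10
Reactants: 16 (2S)-tetrasilyl flavanone of step 9
Product: 17 (2S)-2-(3,4-dihydroxyphenyl)-7-hydroxy-8-[(2E)-4-hydroxy-3-methylbut-2-en-1-yl]-2,3-dihydro-4H-chromen-4-one
Conditions: Et3N·3HF (excess), THF, 0 °C to rt, argon
Reagents that add atoms: none
Why: Fluoride-driven cleavage of the three aryl and one alkyl silyl ethers in a weakly acidic medium, in which neither retro-oxa-Michael racemisation at C2 (a base-promoted process) nor ionisation of the allylic alcohol (a strong-acid process) should take place.

Compound list
1 | 7-hydroxy-4H-chromen-4-one | O=c1ccoc2cc(O)ccc12 | starting material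
2 | allyl bromide | C=CCBr | starting material
3 | 7-(prop-2-en-1-yloxy)-4H-chromen-4-one | C=CCOc1ccc2c(c1)occc2=O | intermediate
4 | 8-(prop-2-en-1-yl)-8H-chromene-4,7-dione (racemic ortho-dienone, not isolated) | C=CCC1C(=O)C=CC2=C1OC=CC2=O | intermediate
5 | 7-hydroxy-8-(prop-2-en-1-yl)-4H-chromen-4-one | C=CCc1c(O)ccc2c1occc2=O | intermediate
6 | 7-[(tert-butyldimethylsilyl)oxy]-8-(prop-2-en-1-yl)-4H-chromen-4-one | C=CCc1c(O[Si](C)(C)C(C)(C)C)ccc2c1occc2=O | intermediate
7 | methacrolein | C=C(C)C=O | starting material
8 | (2E)-4-{7-[(tert-butyldimethylsilyl)oxy]-4-oxo-4H-chromen-8-yl}-2-methylbut-2-enal | C/C(=C\Cc1c(O[Si](C)(C)C(C)(C)C)ccc2c1occc2=O)C=O | intermediate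
9 | 7-[(tert-butyldimethylsilyl)oxy]-8-[(2E)-4-hydroxy-3-methylbut-2-en-1-yl]-4H-chromen-4-one | C/C(=C\Cc1c(O[Si](C)(C)C(C)(C)C)ccc2c1occc2=O)CO | intermediate
10 | 7-[(tert-butyldimethylsilyl)oxy]-8-{(2E)-4-[(tert-butyldimethylsilyl)oxy]-3-methylbut-2-en-1-yl}-4H-chromen-4-one | C/C(=C\Cc1c(O[Si](C)(C)C(C)(C)C)ccc2c1occc2=O)CO[Si](C)(C)C(C)(C)C | intermediate
11 | 4-bromobenzene-1,2-diol | Oc1ccc(Br)cc1O | starting material
12 | 4-bromo-1,2-bis[(tert-butyldimethylsilyl)oxy]benzene | CC(C)(C)[Si](C)(C)Oc1ccc(Br)cc1O[Si](C)(C)C(C)(C)C | intermediate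
13 | {3,4-bis[(tert-butyldimethylsilyl)oxy]phenyl}lithium (not isolated) | [Li]c1ccc(O[Si](C)(C)C(C)(C)C)c(O[Si](C)(C)C(C)(C)C)c1 | intermediate
14 | lithium {3,4-bis[(tert-butyldimethylsilyl)oxy]phenyl}triisopropoxyborate (not isolated) | [Li+].CC(C)O[B-](OC(C)C)(OC(C)C)c1ccc(O[Si](C)(C)C(C)(C)C)c(O[Si](C)(C)C(C)(C)C)c1 | intermediate
15 | {3,4-bis[(tert-butyldimethylsilyl)oxy]phenyl}boronic acid | OB(O)c1ccc(O[Si](C)(C)C(C)(C)C)c(O[Si](C)(C)C(C)(C)C)c1 | intermediate
16 | (2S)-2-{3,4-bis[(tert-butyldimethylsilyl)oxy]phenyl}-7-[(tert-butyldimethylsilyl)oxy]-8-{(2E)-4-[(tert-butyldimethylsilyl)oxy]-3-methylbut-2-en-1-yl}-2,3-dihydro-4H-chromen-4-one | C/C(=C\Cc1c(O[Si](C)(C)C(C)(C)C)ccc2c1O[C@H](c1ccc(O[Si](C)(C)C(C)(C)C)c(O[Si](C)(C)C(C)(C)C)c1)CC2=O)CO[Si](C)(C)C(C)(C)C | intermediate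
17 | (2S)-2-(3,4-dihydroxyphenyl)-7-hydroxy-8-[(2E)-4-hydroxy-3-methylbut-2-en-1-yl]-2,3-dihydro-4H-chromen-4-one | C/C(=C\Cc1c(O)ccc2c1O[C@H](c1ccc(O)c(O)c1)CC2=O)CO | target

Total step count: 10. Longest linear sequence: 8 steps (steps 1–6, 9, 10); steps 7 and 8 form the short second branch.

Steps most likely to fail

Step 9. Insertion of the electron-rich chromone, flanked at C8, into the Rh–aryl bond may be slow enough for protodeboronation of the electron-rich boronic acid to compete. Facial discrimination may also be insufficient, or be eroded by reversible opening of ring C at the enolate stage. The fallback sets out from 10 and 15 and comes back at 16. The two are joined without a chiral ligand by the most active achiral catalyst, [Rh(OH)(cod)]2 in dioxane/H2O, to give the racemic tetrasilyl flavanone F1. A kinetic resolution by asymmetric transfer hydrogenation follows (Cp*RhCl(TsDPEN), the antipode matched to the (2R)-ketone, HCO2H/Et3N, EtOAc). It reduces the (2R)-enantiomer to the cis-(2R,4R)-flavan-4-ol F2, which is separated by chromatography from the untouched (2S)-ketone 16.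

Step 2. Part of the allyl group may migrate to C6 instead of C8, or the pyranone may degrade at the temperature the rearrangement needs. The fallback sets out from 1 and comes back at 5. Electrophilic iodination (N-iodosuccinimide, DMF, 0 °C) at the most activated position between O1 and O7 gives 7-hydroxy-8-iodo-4H-chromen-4-one F3. A Stille coupling with allyltributylstannane (Pd(PPh3)4, DMF, 90 °C) then places the allyl group at C8 at moderate temperature and gives 5.

Step 4. Ruthenium hydride species may shift the allyl double bond into conjugation with ring A, homodimerisation may compete, or turnover next to the bulky silyl ether may be poor. The fallback sets out from 6 and comes back at 8. Lemieux–Johnson cleavage of the terminal alkene (OsO4 cat., NaIO4, 2,6-lutidine, dioxane/H2O) gives {7-[(tert-butyldimethylsilyl)oxy]-4-oxo-4H-chromen-8-yl}acetaldehyde F4. A Wittig reaction with the stabilised ylide 2-(triphenyl-λ5-phosphanylidene)propanal (toluene, 60 °C) then builds the (E)-enal 8.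

Further compounds
F1 | step 9 | racemic 2-{3,4-bis[(tert-butyldimethylsilyl)oxy]phenyl}-7-[(tert-butyldimethylsilyl)oxy]-8-{(2E)-4-[(tert-butyldimethylsilyl)oxy]-3-methylbut-2-en-1-yl}-2,3-dihydro-4H-chromen-4-one | C/C(=C\Cc1c(O[Si](C)(C)C(C)(C)C)ccc2c1OC(c1ccc(O[Si](C)(C)C(C)(C)C)c(O[Si](C)(C)C(C)(C)C)c1)CC2=O)CO[Si](C)(C)C(C)(C)C
F2 | step 9 | (2R,4R)-2-{3,4-bis[(tert-butyldimethylsilyl)oxy]phenyl}-7-[(tert-butyldimethylsilyl)oxy]-8-{(2E)-4-[(tert-butyldimethylsilyl)oxy]-3-methylbut-2-en-1-yl}-3,4-dihydro-2H-chromen-4-ol | C/C(=C\Cc1c(O[Si](C)(C)C(C)(C)C)ccc2c1O[C@@H](c1ccc(O[Si](C)(C)C(C)(C)C)c(O[Si](C)(C)C(C)(C)C)c1)C[C@H]2O)CO[Si](C)(C)C(C)(C)C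
F3 | step 2 | 7-hydroxy-8-iodo-4H-chromen-4-one | O=c1ccoc2c(I)c(O)ccc12
F4 | step 4 | {7-[(tert-butyldimethylsilyl)oxy]-4-oxo-4H-chromen-8-yl}acetaldehyde | O=CCc1c(O[Si](C)(C)C(C)(C)C)ccc2c1occc2=O
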